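Two questions are put to the flasks below: how much Z stands at the end of each, and what shape the row takes.

    J + X → X + E (k1 = 3400 M⁻¹ s⁻¹)
    D + Q + E → Q + Z (k2 = 29000 M⁻² s⁻¹)
    D → L (k3 = 3.8 × 10⁻⁵ s⁻¹)
    J + D → J.D (k4 = 4.2 M⁻¹ s⁻¹)

| flask | J | D | X | Q | time |
|---|---|---|---|---|---|
| ash | 20 mM | 20.0 mM | 40 µM | 40 µM | 30 s |
| larch | 40 mM | 20.0 mM | 40 µM | 40 µM | 30 s |
| oak | 80 mM | 20.0 mM | 40 µM | 40 µM | 30 s |

* [Z] at the end for ash, larch, oak, in this order
* the shape of the row from first to last (falls, then rises / hardly changes / rises, then falls / falls all the way / rises all the way)

- "hardly changes" means that all values lie within two and a half points (for a concentration: within two and a half percent of the largest)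
- run time (ash): 30 s

Steps 1 and 4 both consume J, and both rates carry [J] alike, so their quotient holds no J, and reckoning J spent against D lost takes time out. What stays is the split number, the rate of step 1 over that of step 4 with D at its charge (a selectivity factor): S = 1.62. With a fraction x of D left, the quotient is S/x.

Step 1 alone has a lifetime of 7.35 s, shorter than the run, and leaves 1.69 % of J by the end. Step 2 with D at its charge gives E a lifetime of 43.1 s, longer than that of J, so J is reckoned to pass first and Z to follow.

Two extreme versions can be solved in the head. With S very large, J passes to E, step 4 takes no D, and step 2 speeds up with every added J, so the row rises all the way. With S very small, J takes D one for one, and D and J cancel in ash, whose charges are equal, while larch and oak keep J and lose D, so Z tends to nothing.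

The real S lies between. Dividing the rates and setting step 2 aside, the J spent, counted in D charges, equals the fraction of D lost plus S times ln(D charge over D left). With J reckoned spent, that leaves x = 0.661 in ash, 0.415 in larch and 0.143 in oak. E, in D charges, is then the J charge less the D lost, so the product of D and E in the rate of step 2 is 0.437, 0.588 and 0.450 at that point. Larch stands highest, so my reckoning commits to a row that rises, then falls.

The forecast gave 3.7 mM, 4.3 mM and 3.3 mM, rises, then falls, on the ground that “More J therefore gives more E but also strips out more D as J.D”.

The simulation gives 3.83 mM, 4.91 mM and 3.74 mM, so the row rises, then falls. In ash, step 1 runs 1.6 times as fast as step 4 at the start, which is S, and at 15.0 s D stands at 58.6 % of its charge, which puts the quotient at 2.76, while J.D reaches 32.8 % of the D charge at 30.0 s, against 33.9 % reckoned. In oak, D stands at 8.83 % at 15.0 s, which puts the quotient at 18.3, J.D reaches 78.6 % of the D charge at 30.0 s against 85.7 % reckoned, and 2.7 % of D is left at 30.0 s.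

(All constants are those of an exercise; no experiment stands behind them.)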